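The seven-membered ring (C1, C10, C9, C11, C12, C13, C16; locants below) holds a 1,5-relationship between the furyl ketone C12 and the acetoxy carbon C7 across the C11–C9 bond. With C7 as an enone carbonyl that bond is a Michael retron, so the ring is closed last by an intramolecular Mukaiyama–Michael addition of the acetylfuran enol silane to a tetrasubstituted cyclohexenone, which builds quaternary C9 cis to C1 and then C8. The precursor, with both six-membered rings, the lactone and the furan in place, arises from an enantioenriched tetralin phenol by oxidative dearomatisation (C10–OH) and an oxygen-tethered radical cyclisation that delivers the lactone CH2 cis to that hydroxyl.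

Key step: step 11

Locants (clerodane type): C1 = CH bearing the furan; C2 = CH2; C3=C4 = ring alkene, C4 carrying the lactone carbonyl C18; C5 = quaternary carbon carrying the lactone CH2 (C19); C6 = CH2; C7 = CH–OAc; C8 = CH–CH3; C9 = quaternary C–CH3 (C20); C10 = C–OH; C11 = ring CH2 next to ketone C12; C13–C16 = furan carbons (C13 on C12, C16 on C1). Ring A = C1–C5, C10; ring B = C5–C10; ring C = the seven-membered ring.

Assumption: the (S,S) antipode of the diene ligand in step 2 is the one that delivers (R)-5; compounds 7, 9 and 10 are E/Z mixtures that converge in step 5.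

Step 1
Reactants: 1 3-bromofuran-2-carbaldehyde; 2 (triphenylphosphoranylidene)acetaldehyde
Product: 3 (2E)-3-(3-bromofuran-2-yl)prop-2-enal
Conditions: toluene, 80 °C
Reagents that add atoms: none
Why: Wittig olefination with the formyl-stabilised ylide should give the E-enal, and one equivalent of this weakly nucleophilic ylide limits double homologation.

Step 2
Reactants: 3 (2E)-3-(3-bromofuran-2-yl)prop-2-enal; 4 (4-methoxy-2,3-dimethylphenyl)boronic acid
Product: 5 (3R)-3-(3-bromofuran-2-yl)-3-(4-methoxy-2,3-dimethylphenyl)propanal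
Conditions: [RhCl(C2H4)2]2 (2.5 mol %), (S,S)-Ph-bod* (5.5 mol %), KOH (0.5 equiv), MeOH/H2O 10:1, 30 °C
Reagents that add atoms: none
Why: Rhodium-catalysed asymmetric 1,4-addition of an arylboronic acid (Hayashi–Miyaura reaction) with a chiral diene ligand favours conjugate over carbonyl addition to the enal and sets C1 (R) by ligand-controlled enantiofacial insertion; the furyl bromide should be inert.

Step 3
Reactants: 5 (3R)-3-(3-bromofuran-2-yl)-3-(4-methoxy-2,3-dimethylphenyl)propanal; 6 methyl 2-(dimethoxyphosphoryl)-2-methoxyacetate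
Product: 7 methyl (5R)-5-(3-bromofuran-2-yl)-2-methoxy-5-(4-methoxy-2,3-dimethylphenyl)pent-2-enoate (E/Z)
Conditions: LiN(SiMe3)2 (1.1 equiv), THF, −78 → 0 °C
Reagents that add atoms: none
Why: Horner–Wadsworth–Emmons olefination with the α-methoxy phosphonoacetate anion adds C4 and C18 as the enol ether of an α-keto ester; the alkene geometry is lost in step 5 and no stereocenter is touched.

Step 4
Reactants: 7 methyl (5R)-5-(3-bromofuran-2-yl)-2-methoxy-5-(4-methoxy-2,3-dimethylphenyl)pent-2-enoate; 8 tributyl(1-ethoxyvinyl)stannane
Product: 10 methyl (5R)-5-(3-acetylfuran-2-yl)-2-methoxy-5-(4-methoxy-2,3-dimethylphenyl)pent-2-enoate, via ethoxyvinylfuran 9 (not isolated)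
Conditions: Pd(PPh3)4 (5 mol %), CuI (10 mol %), CsF (2 equiv), DMF, 80 °C; then 1 M HCl, THF, rt
Reagents that add atoms: water (O)
Why: Stille coupling puts a masked acetyl group on furan C13, and dilute acid should hydrolyse the electron-rich ethoxyvinyl ether much faster than the electron-poor α-methoxyacrylate, giving the methyl ketone that later serves as the Michael donor.

Step 5
Reactants: 10 methyl (5R)-5-(3-acetylfuran-2-yl)-2-methoxy-5-(4-methoxy-2,3-dimethylphenyl)pent-2-enoate
Product: 12 methyl (4R)-4-(3-acetylfuran-2-yl)-7-methoxy-5,6-dimethyl-3,4-dihydronaphthalene-1-carboxylate, via methoxytetralin ester 11 (not isolated)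
Conditions: TfOH (1.5 equiv), CH2Cl2, 0 °C → rt
Reagents that add atoms: none
Why: Protonation of the α-methoxyacrylate gives an ester-substituted oxocarbenium ion that alkylates the only free ortho position of the arene (intramolecular Friedel–Crafts cyclialkylation, ring A), and acid-promoted loss of methanol gives the conjugated C3=C4 ester; the acyl-deactivated furan and C1 should be untouched.

Step 6
Reactants: 12 methyl (4R)-4-(3-acetylfuran-2-yl)-7-methoxy-5,6-dimethyl-3,4-dihydronaphthalene-1-carboxylate
Product: 13 methyl (4R)-4-(3-acetylfuran-2-yl)-7-hydroxy-5,6-dimethyl-3,4-dihydronaphthalene-1-carboxylate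
Conditions: BBr3 (3 equiv), CH2Cl2, −78 → 0 °C; MeOH quench
Reagents that add atoms: none
Why: Boron tribromide cleaves the aryl methyl ether at low temperature faster than the conjugated methyl ester, freeing the phenol needed for dearomatisation.

Step 7
Reactants: 13 methyl (4R)-4-(3-acetylfuran-2-yl)-7-hydroxy-5,6-dimethyl-3,4-dihydronaphthalene-1-carboxylate
Product: 14 methyl (4R,4aR)-4-(3-acetylfuran-2-yl)-4a-hydroxy-5,6-dimethyl-7-oxo-3,4,4a,7-tetrahydronaphthalene-1-carboxylate
Conditions: PhI(OAc)2 (1.1 equiv), MeCN/H2O 4:1, 0 °C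
Reagents that add atoms: water (O)
Why: Oxidative dearomatisation of the para-alkylphenol gives the para-quinol; peri strain with the C9 methyl holds the furyl group on C1 pseudoaxial, so water should add to C10 on the opposite face (OH trans to furyl), and the in-plane C1–H is poorly aligned for quinone methide formation.

Step 8
Reactants: 14 methyl (4R,4aR)-4-(3-acetylfuran-2-yl)-4a-hydroxy-5,6-dimethyl-7-oxo-3,4,4a,7-tetrahydronaphthalene-1-carboxylate
Product: 15 the 4a-O-[(bromomethyl)dimethylsilyl] ether of 14
Conditions: BrCH2SiMe2Cl (1.5 equiv), Et3N, DMAP (cat.), CH2Cl2, 0 °C → rt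
Reagents that add atoms: (bromomethyl)chlorodimethylsilane (C[Si](C)(Cl)CBr)
Why: Silylation of the tertiary alcohol with this small chlorosilane installs the tether for the radical cyclisation without affecting the dienone.

Step 9
Reactants: 15 the 4a-O-[(bromomethyl)dimethylsilyl] ether of 14
Product: 16 cyclic siloxane (C5–C19H2–SiMe2–O–C10 ring cis on rings A and B; C7 ketone, C8=C9 enone, C3=C4 methyl ester, furyl on C1)
Conditions: Bu3SnH (1.3 equiv, syringe pump), AIBN (0.2 equiv), benzene, 80 °C, 0.01 M
Reagents that add atoms: none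
Why: Tin hydride generates the nucleophilic α-silyl methyl radical, which should cyclise 5-exo-trig (silicon-tethered Nishiyama–Stork radical cyclisation) onto C5 of the more electron-poor, less substituted enone arm rather than onto the dimethyl-substituted C9; the tether forces the new C5–C19 bond cis to the C10 oxygen.

Step 10
Reactants: 16 cyclic siloxane
Product: 18 tricyclic lactone enone (rings A and B cis-fused, 18,19-lactone, C7 ketone with C8=C9, C10–OH cis to C19, 3-acetylfuran-2-yl on C1 trans to that OH), via diol ester 17 (not isolated)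
Conditions: KF, KHCO3, 30% H2O2, THF/MeOH 1:1, rt; then PPTS (cat.), CH2Cl2, rt
Reagents that add atoms: hydrogen peroxide (OO)
Why: Tamao–Fleming oxidation turns the C19–Si bond into C19–OH with retention and frees the C10 hydroxyl, and the primary alcohol then lactonises onto the adjacent conjugated methyl ester; the tertiary C10–OH cannot, as that would need a bridgehead alkene.

Step 11
Reactants: 18 tricyclic lactone enone
Product: 21 7-oxo tetracycle (target skeleton with C7 ketone), via bis-silyl enol silane 19 (not isolated), via silylated adduct 20 (not isolated)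
Conditions: TMSOTf (3.0 equiv), Et3N (2.2 equiv), CH2Cl2, −78 → 0 °C; then 1 M HCl, THF, rt
Reagents that add atoms: none
Why: Silylation gives the 10-O-TMS ether and the enol silane of the methyl ketone (its only enolisable site; the neopentyl C6 of the enone reacts more slowly), the excess TMSOTf O-silylates the enone, the enol silane carbon C11 attacks the β-carbon C9, and acid then removes the silyl groups. The closest known reaction type is the intramolecular Mukaiyama–Michael addition, including silyl triflate/amine-mediated cyclisations of keto enones that build quaternary carbons. Ring C closes in a 7-exo-trig mode (enol exocyclic) and ends cis-fused to ring B. C9 is controlled by the tether, because the furan hangs from C1 on the face opposite the C10 oxygen and C11 can reach only that face of C9, which places C20 cis to the 10-OH and C19; C8 is set on acidic work-up, where enol protonation and equilibration should leave the methyl equatorial and cis to C20. The step needs site selectivity for the enone over C3 of the alkylidene lactone, which should follow because silyl enol ethers add readily to Lewis-acid-activated enones but poorly to unsaturated esters, the ketone is the more basic carbonyl, and a ring through C3 would be bridged instead of fused.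

Step 12
Reactants: 21 7-oxo tetracycle
Product: 22 7-alcohol (deacetyl target, 7-OH cis to C19 and C20)
Conditions: NaBH4 (1.0 equiv), MeOH/CH2Cl2 1:1, −40 → −10 °C
Reagents that add atoms: none
Why: Axial approach to C7 is blocked by the syn-axial C19 and C20, so hydride should add equatorially and give the axial 7-OH on their face; the dialkyl ketone is more electrophilic than the furyl ketone (a vinylogous ester flanked by a neopentyl CH2) and the lactone.

Step 13
Reactants: 22 7-alcohol
Product: 23 CNP0329797.1 (target)
Conditions: Ac2O (5 equiv), DMAP (1 equiv), pyridine, 40 °C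
Reagents that add atoms: acetic anhydride (CC(=O)OC(C)=O)
Why: DMAP-catalysed acetylation should esterify the secondary 7-OH while the far more hindered tertiary 10-OH stays free.

Compound list
1 | 3-bromofuran-2-carbaldehyde | O=Cc1occc1Br | starting material
2 | (triphenylphosphoranylidene)acetaldehyde | O=CC=P(c1ccccc1)(c1ccccc1)c1ccccc1 | starting material
3 | (2E)-3-(3-bromofuran-2-yl)prop-2-enal | O=C/C=C/c1occc1Br | intermediate
4 | (4-methoxy-2,3-dimethylphenyl)boronic acid | COc1ccc(B(O)O)c(C)c1C | starting material
5 | (3R)-3-(3-bromofuran-2-yl)-3-(4-methoxy-2,3-dimethylphenyl)propanal | O=CC[C@@H](c1occc1Br)c1ccc(OC)c(C)c1C | intermediate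
6 | methyl 2-(dimethoxyphosphoryl)-2-methoxyacetate | COC(=O)C(OC)P(=O)(OC)OC | starting material
7 | methyl (5R)-5-(3-bromofuran-2-yl)-2-methoxy-5-(4-methoxy-2,3-dimethylphenyl)pent-2-enoate (E/Z) | COC(=O)C(OC)=CC[C@@H](c1occc1Br)c1ccc(OC)c(C)c1C | intermediate
8 | tributyl(1-ethoxyvinyl)stannane | CCCC[Sn](CCCC)(CCCC)C(=C)OCC | starting material
9 | methyl (5R)-5-[3-(1-ethoxyvinyl)furan-2-yl]-2-methoxy-5-(4-methoxy-2,3-dimethylphenyl)pent-2-enoate | COC(=O)C(OC)=CC[C@@H](c1occc1C(=C)OCC)c1ccc(OC)c(C)c1C | intermediate (not isolated)
10 | methyl (5R)-5-(3-acetylfuran-2-yl)-2-methoxy-5-(4-methoxy-2,3-dimethylphenyl)pent-2-enoate (E/Z) | COC(=O)C(OC)=CC[C@@H](c1occc1C(C)=O)c1ccc(OC)c(C)c1C | intermediate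
11 | methyl (4R)-4-(3-acetylfuran-2-yl)-1,7-dimethoxy-5,6-dimethyl-1,2,3,4-tetrahydronaphthalene-1-carboxylate (both C1 epimers) | COC(=O)C1(OC)CC[C@@H](c2occc2C(C)=O)c2c(C)c(C)c(OC)cc12 | intermediate (not isolated)
12 | methyl (4R)-4-(3-acetylfuran-2-yl)-7-methoxy-5,6-dimethyl-3,4-dihydronaphthalene-1-carboxylate | COC(=O)C1=CC[C@@H](c2occc2C(C)=O)c2c(C)c(C)c(OC)cc12 | intermediate
13 | methyl (4R)-4-(3-acetylfuran-2-yl)-7-hydroxy-5,6-dimethyl-3,4-dihydronaphthalene-1-carboxylate | COC(=O)C1=CC[C@@H](c2occc2C(C)=O)c2c(C)c(C)c(O)cc12 | intermediate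
14 | methyl (4R,4aR)-4-(3-acetylfuran-2-yl)-4a-hydroxy-5,6-dimethyl-7-oxo-3,4,4a,7-tetrahydronaphthalene-1-carboxylate | COC(=O)C1=CC[C@@H](c2occc2C(C)=O)[C@@]2(O)C(C)=C(C)C(=O)C=C12 | intermediate
15 | 4a-O-[(bromomethyl)dimethylsilyl] ether of 14 | COC(=O)C1=CC[C@@H](c2occc2C(C)=O)[C@@]2(O[Si](C)(C)CBr)C(C)=C(C)C(=O)C=C12 | intermediate
16 | cyclic siloxane (C5–CH2–SiMe2–O–C10, cis) | O=C1C[C@@]2(C[Si](C)(C)O3)C(C(=O)OC)=CC[C@@H](c4occc4C(C)=O)[C@@]23C(C)=C1C | intermediate
17 | diol ester (C19H2OH on C5, free C10–OH, methyl ester on C4) | O=C1C[C@@]2(CO)C(C(=O)OC)=CC[C@@H](c3occc3C(C)=O)[C@@]2(O)C(C)=C1C | intermediate (not isolated)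
18 | tricyclic lactone enone (key-step substrate) | O=C1C[C@@]23COC(=O)C2=CC[C@@H](c2occc2C(C)=O)[C@@]3(O)C(C)=C1C | intermediate
19 | 10-O-TMS ether and trimethylsilyl enol ether of the acetyl group of 18 | O=C1C[C@@]23COC(=O)C2=CC[C@@H](c2occc2C(=C)O[Si](C)(C)C)[C@@]3(O[Si](C)(C)C)C(C)=C1C | intermediate (not isolated)
20 | tetracyclic C7 trimethylsilyl enol ether, 10-O-TMS | C[Si](C)(C)OC1=C(C)[C@]2(C)CC(=O)c3ccoc3[C@@H]3CC=C4C(=O)OC[C@@]4(C1)[C@]23O[Si](C)(C)C | intermediate (not isolated)
21 | 7-oxo tetracycle | O=C1C[C@@]23COC(=O)C2=CC[C@H]2c4occc4C(=O)C[C@@](C)([C@@H]1C)[C@]23O | intermediate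
22 | 7-alcohol (deacetyl target) | O[C@@H]1C[C@@]23COC(=O)C2=CC[C@H]2c4occc4C(=O)C[C@@](C)([C@@H]1C)[C@]23O | intermediate
23 | CNP0329797.1 | CC(=O)O[C@@H]1C[C@@]23COC(=O)C2=CC[C@H]2c4occc4C(=O)C[C@@](C)([C@@H]1C)[C@]23O | target

Total step count: 13. Longest linear sequence: 13 steps (from 1).

Steps most likely to fail

Step 11. Bond formation at the fully substituted C9 may be too slow, the enol silane may instead add to C3 of the alkylidene lactone, or the enone may be silylated at C6 and so lose its acceptor character. Fallback: from 18, LiOH in THF/H2O would open the lactone to the lithium salt of seco-acid F1, whose carboxylate-bearing alkene no longer accepts nucleophiles. KOt-Bu in t-BuOH/THF would then bring about the anionic intramolecular Michael addition of the methyl ketone enolate to C9 and give tetracyclic seco-acid F2. Acidification (1 M HCl) would re-form the lactone built in step 10 and return to 21.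

Step 9. The radical may attack C9 of the other enone arm, or be reduced before it cyclises. Fallback: from 14, Me3SnOH (1,2-dichloroethane, 80 °C) would hydrolyse the methyl ester to quinol acid F3. ClCH2OSO2Cl, NaHCO3 and Bu4NHSO4 in CH2Cl2/H2O would give chloromethyl ester F4. Bu3SnH/AIBN (benzene, 80 °C, slow addition) would then generate the acyloxymethyl radical, which can reach only C5 (5-exo-trig) and should add anti to the C1 branch, closing the lactone directly and returning to 18.

Step 7. Water capture may lose facial selectivity, the benzylic C1–H may be lost to give a quinone methide, or the product may be over-oxidised. Fallback: from 13, Oxone/NaHCO3 in MeCN/H2O (singlet oxygen formed in the flask adds to the phenolate at the para carbon, anti to the furyl group; the acyl-deactivated furan reacts far more slowly) would give para-hydroperoxide F5, and dimethyl sulfide would reduce it to 14.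

Further compounds
F1 | step 11 | seco-acid of 18 (lactone opened; formed as its lithium salt) | O=C1C[C@@]2(CO)C(C(=O)O)=CC[C@@H](c3occc3C(C)=O)[C@@]2(O)C(C)=C1C
F2 | step 11 | tetracyclic seco-acid (ring C closed, lactone open) | O=C1C[C@@]2(CO)C(C(=O)O)=CC[C@H]3c4occc4C(=O)C[C@@](C)([C@@H]1C)[C@@]23O
F3 | step 9 | quinol acid (carboxylic acid of 14) | OC(=O)C1=CC[C@@H](c2occc2C(C)=O)[C@@]2(O)C(C)=C(C)C(=O)C=C12
F4 | step 9 | chloromethyl ester of F3 | ClCOC(=O)C1=CC[C@@H](c2occc2C(C)=O)[C@@]2(O)C(C)=C(C)C(=O)C=C12
F5 | step 7 | para-hydroperoxide (4a-OOH analogue of 14) | COC(=O)C1=CC[C@@H](c2occc2C(C)=O)[C@@]2(OO)C(C)=C(C)C(=O)C=C12
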